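## Analysis of the target

The target is a cyclohex-2-enone fused to an oxirane (7-oxabicyclo[4.1.0]hept-3-en-2-one). One ring numbering is used throughout: C1 is the ketone carbon, C2 carries the (E)-hept-1-enyl group, C3 carries the hydroxymethyl group (its carbon is C7), C4 is the secondary carbinol, C5 is the oxirane CH, and C6 is the quaternary oxirane carbon bearing the (E)-2-methylbut-2-enoic acid chain.

There are three contiguous stereocentres, C4 (R), C5 (S) and C6 (S). The oxirane can only be cis-fused, so C5 follows from C6. The C4 hydroxyl lies on the ring face opposite to the oxirane oxygen.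

The α,β-epoxy ketone and the γ-hydroxy enone are base-labile, and the cross-conjugated diene, the free acid and the primary allylic alcohol limit the end-game. Any intermediate with the C6 oxygen β to an enolisable ketone can expel it and end as an achiral phenol or quinone.

The difficulty is that every ring carbon is functionalised, the C2=C3 alkene is tetrasubstituted, and C6 is a fully substituted oxygenated carbon with no neighbouring stereocentre to set it.

The strategy rests on two features. C4–C5–C6–C1 is a four-carbon chain with the oxygenated quaternary C6 in the middle, the pattern of a mirror-symmetric 3,3-disubstituted cyclobutanone. C2=C3 with its alkenyl and oxymethyl groups is the internal alkyne of a conjugated enyne. Inserting that alkyne into one of the two enantiotopic acyl–CH2 bonds gives the ring, the alkene and C6 at once. C4 then arrives as a ketone and C1 as a methylene, which defines the remaining work.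

## Retrosynthetic reasoning

**35 from 34.** No skeletal bond is cut. The acid and the C7 hydroxyl are carried as silicon-based groups (in 34) that one fluoride treatment removes, because the epoxy ketone and γ-hydroxy enone of 35 would not tolerate ester hydrolysis with hydroxide.

**34 from 33.** The C4–H bond is cut, leading back to the epoxy ene-dione 33. C4 comes out of the ring-forming step as a carbonyl and is needed as such to functionalise C5, so the carbinol is made last. The forward reduction must choose C4 over C1 and deliver hydride from the oxirane face.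

**33 from 31 (through 32).** The O–C5 bond of the oxirane is cut. The oxirane oxygen is the C6 oxygen that has been in the molecule since the cyclobutanone, so C6 is never touched. Forward, the tertiary silyl ether of 31 is removed to give bromohydrin 32, and the alkoxide displaces bromide at C5. Only the cis-fused oxirane can form, so C6 dictates C5.

**31 from 29 (through 30).** The C5–Br bond is cut. In ene-dione 29 the only α-hydrogens are on C5, since C1 is flanked by the quaternary C6 and by C2, so enolisation is regiospecific. The leaving group is introduced through the silyl enol ether 30.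

**29 from 23 and 28.** The side-chain C=C is cut, leading to aldehyde 23 and the stabilised ylide 28, which gives the (E)-trisubstituted enoate. The olefination is placed late because the two-carbon arm on C6 is first needed as an alcohol for the C1 oxidation.

**23 from 22, and 22 from 19 (through 20 and 21).** The C1=O bond is traced back to the C1 methylene of 19, and this is where the plan had to be repaired. An ordinary enone γ-oxidation cannot be relied on here. Base enolises only towards C5, where the enolate is linearly conjugated with the diene. A radical or hydride abstraction would prefer the allylic CH2 of the heptenyl chain (a more delocalised radical) or the silyloxymethyl CH2 over C1. The hydroxyethyl arm of 19, however, places an oxygen exactly five atoms from the C1 hydrogens. Its nitrite 20 therefore hands the oxidation to C1 through a six-membered hydrogen transfer, giving oxime 22 via the nitroso compound 21. The oxime is already at the ketone oxidation level and is oxidised to 23 together with the alcohol.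

**19 from 18, and 18 from 16 (through 17).** No skeletal bond is cut. The acetal of 16 is opened to aldehyde 18 and reduced to alcohol 19. The acetal is kept in the ring-forming step because it is inert to zerovalent nickel.

**16 from 7 and 13 (through 14 and 15).** C3–C4 and C1–C2 are cut, which removes the two alkyne carbons from the ring and leaves the prochiral cyclobutanone 7 and the enyne 13. This is the only disconnection that reduces the ring, the tetrasubstituted diene unit and the C6 stereocentre to two achiral pieces. Forward, the catalyst must select one of two enantiotopic C–C bonds and one alkyne orientation, and the metallacycle 15 must close before it loses the β-silyloxy group.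

**7 from 6, 6 from 3 and 4 (through 5), 3 from 1 (through 2).** The four-membered ring is cut into the ketene 5 (from 4) and the silyl enol ether 3 of ketone 1. The [2+2] places the silyloxy carbon opposite the carbonyl, and dechlorination of 6 restores the mirror plane.

**13 from 9 and 12; 9 from 8; 12 from 10 (through 11).** The sp–sp2 bond of the enyne is cut, leading to the propargyl ether 9 and the (E)-alkenyl iodide 12. The iodide comes from alkyne 10 by syn-hydrometalation (11), which fixes the alkene geometry.

**28 from 26 (through 27); 26 from 24 and 25.** The ylide is assembled from the bromo ester 26, itself from alcohol 24 and acyl bromide 25. This ester is chosen so that fluoride frees the acid at the end.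

## Alternatives that were turned down

**Alternative 1:** Payne shift on an epoxy para-quinol.
- **Disconnection:** the O–C5 bond of the oxirane is traced back to a C4–C5 oxirane and a C6 silyl ether in A1, a para-quinol derivative with the ketone at C3 and no C7 yet.
- **Forward key step:** a buffered fluoride source frees the C6 alkoxide of A1, which opens the neighbouring oxirane at C5 and gives A2. C7 is then added to the C3 ketone, and a 1,3-oxidative transposition with hexavalent chromium moves the carbonyl to C1.
- **For it:** para-quinols come from phenols in one oxidation. The Payne step is a stereospecific SN2, so the anti relation between the C4 hydroxyl and the new oxirane is guaranteed. On this point it is stronger than the chosen route, which depends on a facially selective reduction.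
- **Against it:** the absolute configuration has to come from an enantioselective epoxidation of a dienone, which is hard to control, or from a resolution. The liberated C4 alkoxide sits next to a ketone and can undergo α-ketol shifts, and the Payne equilibrium is reversible. The later 1,2-addition and chromium transposition must be run next to an oxirane, a free or protected C4 hydroxyl and the diene.
- **Comparison:** the chosen route sets C6 by catalysis and brings in both alkene substituents with the ring, at the price of a riskier key step.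

**Alternative 2:** ring-closing enyne metathesis.
- **Disconnection:** the C2=C3 bond and the exocyclic vinyl C=C are cut, leading to the acyclic epoxy enyne A3.
- **Forward key step:** the second-generation Grubbs catalyst (H2IMes)(PCy3)Cl2Ru=CHPh joins the C1 ethynyl group and the C3 methylidene of A3 to give the vinylcyclohexene A4. The vinyl group is then extended by cross-metathesis.
- **For it:** C1 is already oxygenated, so the hardest oxidation of the chosen route does not arise; here the alternative is clearly stronger. All four stereocentres can be set in the open chain by established asymmetric reactions.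
- **Against it:** the ring alkene formed is tetrasubstituted, and a 1,1-disubstituted alkene next to a silyloxy-bearing carbon is a poor partner for the ruthenium vinylcarbene. A3 needs a long linear sequence with a quaternary oxirane, and the pentyl group still has to be added afterwards.
- **Comparison:** the chosen route reaches the complete carbocycle from two achiral pieces of three steps each.

**Alternative 3:** chromium-mediated ring closure at C3–C4.
- **Disconnection:** the C3–C4 bond is cut, leading to the acyclic epoxy aldehyde A5 with a C3 alkenyl iodide.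
- **Forward key step:** CrCl2 (divalent chromium) with catalytic NiCl2 (divalent nickel) couples the iodide and the aldehyde of A5, closing the ring and forming the C4 carbinol in A6.
- **For it:** the coupling is mild and tolerant, C1 is already oxygenated, and the C4 hydroxyl is created directly. In reliability of the ring-closing step it is superior to the chosen key step.
- **Against it:** A5 needs a geometrically defined tetrasubstituted dienyl iodide and an α,β-epoxy aldehyde, both hard to make and to keep. The C4 configuration in the closure is not controlled, and chromium is used in large excess. The linear sequence to A5 is long.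
- **Comparison:** the chosen route is shorter and convergent, and relays C5 from C6 and C4 from the oxirane, but carries more risk in a single step.

Key step: step 7

**Assumptions**
- The target is taken as drawn: (4R,5S,6S) in the ring numbering above, C4 hydroxyl anti to the oxirane.
- Which enantiomer of the phosphoramidite gives (S) at C6 cannot be predicted with confidence. The route is written for the enantiomer that does; both are available.
- The primary silyl ether is changed from tert-butyldimethylsilyl to tert-butyldiphenylsilyl so that the tertiary triethylsilyl ether can later be removed by acid without touching it.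

## Steps

**Step 1**
Reactants: 1 4,4-dimethoxybutan-2-one
Product: 3 [(4,4-dimethoxybut-1-en-2-yl)oxy]triethylsilane, via lithium enolate 2 (not isolated)
Conditions: LiN(i-Pr)2, THF, −78 °C; then Et3SiCl, −78 to 0 °C
Reagents that add atoms: chlorotriethylsilane, CC[Si](Cl)(CC)CC
Why: Kinetic deprotonation by the hindered amide takes place at the methyl group, since the methylene is shielded by the acetal carbon, and the terminal enolate is silylated on oxygen (kinetic enolate O-silylation); the low temperature suppresses β-methoxide loss from any internal enolate.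

**Step 2**
Reactants: 3 [(4,4-dimethoxybut-1-en-2-yl)oxy]triethylsilane; 4 trichloroacetyl chloride
Product: 6 rac-2,2-dichloro-3-(2,2-dimethoxyethyl)-3-[(triethylsilyl)oxy]cyclobutan-1-one, via dichloroketene 5 (not isolated)
Conditions: Zn–Cu couple, POCl3, Et2O, 25 °C
Reagents that add atoms: none
Why: Dichloroketene formed by zinc dechlorination adds to the electron-rich enol ether in a [2+2] cycloaddition; the nucleophilic CH2 terminus bonds to the ketene carbonyl carbon, so the silyloxy carbon ends up opposite the ketone, and POCl3 binds ZnCl2 to protect the acetal and the strained β-silyloxy ketone.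

**Step 3**
Reactants: 6 rac-2,2-dichloro-3-(2,2-dimethoxyethyl)-3-[(triethylsilyl)oxy]cyclobutan-1-one
Product: 7 3-(2,2-dimethoxyethyl)-3-[(triethylsilyl)oxy]cyclobutan-1-one
Conditions: Zn dust, NH4Cl, MeOH, 25 °C
Reagents that add atoms: none
Why: Zinc removes both α-chlorines by reductive dehalogenation under nearly neutral conditions that spare the acetal and the silyl ether; the product has a mirror plane through C=O and C3 and is prochiral.

**Step 4**
Reactants: 8 prop-2-yn-1-ol
Product: 9 tert-butyl(diphenyl)(prop-2-yn-1-yloxy)silane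
Conditions: t-BuPh2SiCl, imidazole, CH2Cl2, 0 to 25 °C
Reagents that add atoms: tert-butyl(chloro)diphenylsilane, CC(C)(C)[Si](Cl)(c1ccccc1)c1ccccc1
Why: Standard silylation of a primary alcohol; the tert-butyldiphenylsilyl ether is inert to zerovalent nickel and survives the later acid removal of the tertiary triethylsilyl ether.

**Step 5**
Reactants: 10 hept-1-yne
Product: 12 (1E)-1-iodohept-1-ene, via alkenylzirconocene chloride 11 (not isolated)
Conditions: Cp2Zr(H)Cl, THF, 25 °C; then I2, 0 °C
Reagents that add atoms: iodine, II
Why: Hydrozirconation adds Zr–H syn across the alkyne with zirconium at the terminal carbon, and iodinolysis of the C–Zr bond proceeds with retention, which fixes the (E) geometry.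

**Step 6**
Reactants: 9 tert-butyl(diphenyl)(prop-2-yn-1-yloxy)silane; 12 (1E)-1-iodohept-1-ene
Product: 13 tert-butyl{[(4E)-dec-4-en-2-yn-1-yl]oxy}diphenylsilane
Conditions: PdCl2(PPh3)2 (2 mol %, divalent palladium), CuI (4 mol %, monovalent copper), Et3N, THF, 25 °C
Reagents that add atoms: none
Why: Sonogashira coupling of a terminal alkyne with an alkenyl iodide proceeds with retention of the alkene geometry and gives the conjugated enyne.

**Step 7**
Reactants: 7 3-(2,2-dimethoxyethyl)-3-[(triethylsilyl)oxy]cyclobutan-1-one; 13 tert-butyl{[(4E)-dec-4-en-2-yn-1-yl]oxy}diphenylsilane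
Product: 16 (5S)-2-{[tert-butyl(diphenyl)silyl]oxymethyl}-5-(2,2-dimethoxyethyl)-3-[(1E)-hept-1-en-1-yl]-5-[(triethylsilyl)oxy]cyclohex-2-en-1-one, via oxanickelacyclopentene 14 (not isolated), via seven-membered nickelacycle 15 (not isolated)
Conditions: Ni(cod)2 (10 mol %, zerovalent nickel), chiral phosphoramidite L* [(S)-1,1'-binaphthyl-2,2'-diyl N,N-bis((R)-1-phenylethyl)phosphoramidite or its enantiomer] (20 mol %), toluene, 40 °C
Reagents that add atoms: none
Why: Proposed new method: zerovalent nickel carrying the chiral phosphoramidite couples the ketone carbonyl of 7 with the alkyne of 13 by oxidative cyclisation to 14, and the new C3–C4 bond forms at the alkyne carbon remote from the alkene because the alkenyl-bearing carbon is held on nickel by η3 coordination of the enyne. β-Carbon elimination, driven by release of the four-ring strain, then breaks one of the two enantiotopic acyl–CH2 bonds to give 15, and C(sp3)–C(sp2) reductive elimination forms C1–C2. The closest known chemistry is the racemic nickel-catalysed intermolecular [4+2] of cyclobutanones with alkynes and the enantioselective desymmetrising C–C activation of 3,3-disubstituted cyclobutanones in tethered systems; an intermolecular enantioselective version with an enyne and a 3-silyloxy group has not been shown. The six-membered ring is closed by reductive elimination from the seven-membered metallacycle, that is by formal insertion of the two alkyne carbons into the acyl–Cα bond and not by cyclisation of an open chain. The only new stereocentre, C6, is fixed in the β-carbon elimination, where the chiral pocket of the ligand decides which CH2 group passes to nickel. The step needs enantiotopic-bond selection (ligand), one alkyne orientation (the conjugated alkene of 13) and reductive elimination faster than β-silyloxide loss from 15, which the bulky triethylsilyl ether and the π-accepting phosphoramidite are meant to secure.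

**Step 8**
Reactants: 16 cyclohexenone acetal (5S)
Product: 18 2-[(1S)-4-{[tert-butyl(diphenyl)silyl]oxymethyl}-3-[(1E)-hept-1-en-1-yl]-5-oxo-1-[(triethylsilyl)oxy]cyclohex-3-en-1-yl]acetaldehyde, via collidinium N,O-acetal triflate 17 (not isolated)
Conditions: Et3SiOTf, 2,4,6-collidine, CH2Cl2, 0 °C; then H2O
Reagents that add atoms: water, O
Why: The silyl triflate ionises the dimethyl acetal and collidine traps the oxocarbenium ion as a pyridinium salt that water hydrolyses to the aldehyde (base-buffered acetal cleavage); no protic acid is present, so the tertiary silyl ether, the β-silyloxy ketone and the diene are not endangered.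

**Step 9**
Reactants: 18 aldehyde (1S)
Product: 19 (5S)-2-{[tert-butyl(diphenyl)silyl]oxymethyl}-3-[(1E)-hept-1-en-1-yl]-5-(2-hydroxyethyl)-5-[(triethylsilyl)oxy]cyclohex-2-en-1-one
Conditions: NaBH(OAc)3, ClCH2CH2Cl, 25 °C
Reagents that add atoms: none
Why: The triacetoxyborohydride reduces aldehydes but not the hindered conjugated ketone (chemoselective hydride reduction); the non-basic medium prevents silyl migration to the new primary hydroxyl, which lies five atoms from the C1 hydrogens.

**Step 10**
Reactants: 19 hydroxyethyl enone (5S)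
Product: 22 (5S)-2-{[tert-butyl(diphenyl)silyl]oxymethyl}-3-[(1E)-hept-1-en-1-yl]-4-(hydroxyimino)-5-(2-hydroxyethyl)-5-[(triethylsilyl)oxy]cyclohex-2-en-1-one, via nitrite ester 20 (not isolated), via C-nitroso compound 21 (not isolated)
Conditions: t-BuONO, CH2Cl2, 25 °C, dark; evaporate; hν (365 nm), benzene, 15 °C; then i-PrOH, 60 °C
Reagents that add atoms: tert-butyl nitrite, CC(C)(C)ON=O
Why: Barton nitrite ester reaction: photolysis of 20 gives an alkoxy radical that abstracts hydrogen through a six-membered transition state, and of the two positions within reach the allylic C1–H is much weaker and better polarity-matched than the C5–H next to the carbonyl; the allylic radical recombines with NO at C1 and 21 tautomerises to the conjugated oxime. The intramolecular relay is used because an intermolecular γ-oxidation would have to compete with the allylic CH2 groups of the heptenyl and silyloxymethyl substituents, and base enolises only towards C5.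

**Step 11**
Reactants: 22 oxime alcohol (5S)
Product: 23 2-[(1S)-4-{[tert-butyl(diphenyl)silyl]oxymethyl}-3-[(1E)-hept-1-en-1-yl]-2,5-dioxo-1-[(triethylsilyl)oxy]cyclohex-3-en-1-yl]acetaldehyde
Conditions: Dess–Martin periodinane (pentavalent iodine), NaHCO3, water-saturated CH2Cl2, 0 to 25 °C
Reagents that add atoms: water, O
Why: The periodinane oxidises the primary alcohol to the aldehyde and cleaves the oxime oxidatively to the ketone (periodinane deoximation), so the ene-dione and the aldehyde appear in one operation; bicarbonate protects the tertiary silyl ether from the acetic acid formed.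

**Step 12**
Reactants: 24 2-(trimethylsilyl)ethan-1-ol; 25 2-bromopropanoyl bromide
Product: 26 rac-2-(trimethylsilyl)ethyl 2-bromopropanoate
Conditions: pyridine, CH2Cl2, 0 °C
Reagents that add atoms: none
Why: Acylation of the alcohol by the acyl bromide; the 2-(trimethylsilyl)ethyl ester is chosen because fluoride cleaves it at the end without hydroxide.

**Step 13**
Reactants: 26 rac-2-(trimethylsilyl)ethyl 2-bromopropanoate
Product: 28 2-(trimethylsilyl)ethyl 2-(triphenyl-λ5-phosphanylidene)propanoate, via phosphonium bromide 27 (not isolated)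
Conditions: PPh3, toluene, 80 °C; then aq. NaOH, CH2Cl2, 0 °C
Reagents that add atoms: triphenylphosphine, c1ccc(cc1)P(c1ccccc1)c1ccccc1
Why: SN2 quaternisation of the phosphine by the α-bromo ester and deprotonation of the acidic α-C–H give the stabilised ylide.

**Step 14**
Reactants: 23 ene-dione aldehyde (1S); 28 ylide
Product: 29 2-(trimethylsilyl)ethyl (2E)-4-[(1S)-4-{[tert-butyl(diphenyl)silyl]oxymethyl}-3-[(1E)-hept-1-en-1-yl]-2,5-dioxo-1-[(triethylsilyl)oxy]cyclohex-3-en-1-yl]-2-methylbut-2-enoate
Conditions: toluene, 50 °C
Reagents that add atoms: none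
Why: Wittig reaction of a stabilised α-methyl ylide is (E)-selective and takes place at the aldehyde only, the two ring ketones being hindered and conjugated; the neutral conditions avoid enolisation at C5.

**Step 15**
Reactants: 29 ene-dione ester (1S)
Product: 31 2-(trimethylsilyl)ethyl (2E)-4-[(1R,6S)-6-bromo-4-{[tert-butyl(diphenyl)silyl]oxymethyl}-3-[(1E)-hept-1-en-1-yl]-2,5-dioxo-1-[(triethylsilyl)oxy]cyclohex-3-en-1-yl]-2-methylbut-2-enoate (bromine trans to the silyloxy group), via trimethylsilyl enol ether 30 (not isolated)
Conditions: LiN(SiMe3)2 added to 29 and Me3SiCl in THF, −78 °C; then N-bromosuccinimide, THF, −78 to −20 °C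
Reagents that add atoms: N-bromosuccinimide, O=C1CCC(=O)N1Br
Why: C5 carries the only α-hydrogens of the ene-dione, so enolisation is regiospecific; silylation in situ at −78 °C keeps the enolate from expelling the β-silyloxy group, and the silyl enol ether is brominated at C5 (electrophilic α-bromination). Bromine should enter anti to the bulky silyloxy group, but either C5 epimer serves, because the α-bromo ketone epimerises under the closure conditions of step 16.

**Step 16**
Reactants: 31 bromo ene-dione (1R,6S)
Product: 33 2-(trimethylsilyl)ethyl (2E)-4-[(1S,6R)-4-{[tert-butyl(diphenyl)silyl]oxymethyl}-3-[(1E)-hept-1-en-1-yl]-2,5-dioxo-7-oxabicyclo[4.1.0]hept-3-en-1-yl]-2-methylbut-2-enoate, via bromohydrin 32 (not isolated)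
Conditions: camphorsulfonic acid (10 mol %), MeOH/CH2Cl2, 0 °C; then K2CO3, 0 °C
Reagents that add atoms: none
Why: Acid methanolysis removes the tertiary triethylsilyl ether and leaves the tert-butyldiphenylsilyl ether and the silylethyl ester; carbonate then closes the oxirane by intramolecular SN2 at C5 with inversion (halohydrin closure). Only the cis-fused oxirane can form, so C5 is set by C6.

**Step 17**
Reactants: 33 epoxy ene-dione (1S,6R)
Product: 34 2-(trimethylsilyl)ethyl (2E)-4-[(1S,5R,6S)-4-{[tert-butyl(diphenyl)silyl]oxymethyl}-3-[(1E)-hept-1-en-1-yl]-5-hydroxy-2-oxo-7-oxabicyclo[4.1.0]hept-3-en-1-yl]-2-methylbut-2-enoate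
Conditions: i-Bu2AlH (1.1 equiv), toluene, −78 °C; aq. KNaC4H4O6 work-up
Reagents that add atoms: none
Why: Substrate-directed reduction: the Lewis acidic aluminium hydride should bind the oxirane oxygen and pass hydride to the adjacent C4 carbonyl from that face, which places the new hydroxyl anti to the oxirane (C4 R). C4 is preferred over C1 because C1 is flanked by the quaternary C6 and the alkenyl-bearing C2, and ketones react before the hindered enoate at −78 °C.

**Step 18**
Reactants: 34 protected epoxy alcohol (1S,5R,6S)
Product: 35 (2E)-4-[(1S,5R,6S)-3-[(1E)-hept-1-en-1-yl]-5-hydroxy-4-(hydroxymethyl)-2-oxo-7-oxabicyclo[4.1.0]hept-3-en-1-yl]-2-methylbut-2-enoic acid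
Conditions: tris(dimethylamino)sulfonium difluorotrimethylsilicate, DMF, 0 to 25 °C; aq. NH4Cl work-up
Reagents that add atoms: none
Why: Fluoride cleaves the Si–O bond of the primary silyl ether and triggers β-elimination of the 2-(trimethylsilyl)ethyl ester (global fluoride desilylation) under nearly neutral conditions that the epoxy ketone and γ-hydroxy enone should tolerate; no stereocentre is touched.

## Compound list

1 | 4,4-dimethoxybutan-2-one | CC(=O)CC(OC)OC | starting material
2 | lithium 4,4-dimethoxybut-1-en-2-olate | [Li]OC(=C)CC(OC)OC | intermediate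
3 | [(4,4-dimethoxybut-1-en-2-yl)oxy]triethylsilane | C=C(O[Si](CC)(CC)CC)CC(OC)OC | intermediate
4 | trichloroacetyl chloride | ClC(=O)C(Cl)(Cl)Cl | starting material
5 | dichloroketene | ClC(Cl)=C=O | intermediate
6 | rac-2,2-dichloro-3-(2,2-dimethoxyethyl)-3-[(triethylsilyl)oxy]cyclobutan-1-one | O=C1CC(O[Si](CC)(CC)CC)(CC(OC)OC)C1(Cl)Cl | intermediate
7 | 3-(2,2-dimethoxyethyl)-3-[(triethylsilyl)oxy]cyclobutan-1-one | O=C1CC(O[Si](CC)(CC)CC)(CC(OC)OC)C1 | intermediate
8 | prop-2-yn-1-ol | C#CCO | starting material
9 | tert-butyl(diphenyl)(prop-2-yn-1-yloxy)silane | C#CCO[Si](c1ccccc1)(c1ccccc1)C(C)(C)C | intermediate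
10 | hept-1-yne | CCCCCC#C | starting material
11 | chlorobis(cyclopentadienyl)[(1E)-hept-1-en-1-yl]zirconium | CCCCC/C=C/[Zr](Cl)(C1C=CC=C1)C1C=CC=C1 | intermediate
12 | (1E)-1-iodohept-1-ene | CCCCC/C=C/I | intermediate
13 | tert-butyl{[(4E)-dec-4-en-2-yn-1-yl]oxy}diphenylsilane | CCCCC/C=C/C#CCO[Si](c1ccccc1)(c1ccccc1)C(C)(C)C | intermediate
14 | spiro oxanickelacyclopentene from 7 and 13 (nickel bonded to the oxygen on the former carbonyl carbon and to the heptenyl-bearing alkene carbon; ligand on nickel not drawn) | CCCCC/C=C/C1=C(CO[Si](c2ccccc2)(c2ccccc2)C(C)(C)C)C2(CC(O[Si](CC)(CC)CC)(CC(OC)OC)C2)O[Ni]1 | intermediate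
15 | seven-membered nickelacycle after β-carbon elimination, (S) at the silyloxy carbon (nickel bonded to the C1 methylene and to C2; ligand not drawn) | CCCCC/C=C/C1=C(CO[Si](c2ccccc2)(c2ccccc2)C(C)(C)C)C(=O)C[C@@](O[Si](CC)(CC)CC)(CC(OC)OC)C[Ni]1 | intermediate
16 | (5S)-2-{[tert-butyl(diphenyl)silyl]oxymethyl}-5-(2,2-dimethoxyethyl)-3-[(1E)-hept-1-en-1-yl]-5-[(triethylsilyl)oxy]cyclohex-2-en-1-one | CCCCC/C=C/C1=C(CO[Si](c2ccccc2)(c2ccccc2)C(C)(C)C)C(=O)C[C@@](O[Si](CC)(CC)CC)(CC(OC)OC)C1 | intermediate
17 | 1-{2-[(1S)-4-{[tert-butyl(diphenyl)silyl]oxymethyl}-3-[(1E)-hept-1-en-1-yl]-5-oxo-1-[(triethylsilyl)oxy]cyclohex-3-en-1-yl]-1-methoxyethyl}-2,4,6-trimethylpyridinium trifluoromethanesulfonate (both epimers at the N,O-acetal carbon) | CCCCC/C=C/C1=C(CO[Si](c2ccccc2)(c2ccccc2)C(C)(C)C)C(=O)C[C@@](O[Si](CC)(CC)CC)(CC(OC)[n+]2c(C)cc(C)cc2C)C1.[O-]S(=O)(=O)C(F)(F)F | intermediate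
18 | 2-[(1S)-4-{[tert-butyl(diphenyl)silyl]oxymethyl}-3-[(1E)-hept-1-en-1-yl]-5-oxo-1-[(triethylsilyl)oxy]cyclohex-3-en-1-yl]acetaldehyde | CCCCC/C=C/C1=C(CO[Si](c2ccccc2)(c2ccccc2)C(C)(C)C)C(=O)C[C@@](O[Si](CC)(CC)CC)(CC=O)C1 | intermediate
19 | (5S)-2-{[tert-butyl(diphenyl)silyl]oxymethyl}-3-[(1E)-hept-1-en-1-yl]-5-(2-hydroxyethyl)-5-[(triethylsilyl)oxy]cyclohex-2-en-1-one | CCCCC/C=C/C1=C(CO[Si](c2ccccc2)(c2ccccc2)C(C)(C)C)C(=O)C[C@@](O[Si](CC)(CC)CC)(CCO)C1 | intermediate
20 | 2-[(1S)-4-{[tert-butyl(diphenyl)silyl]oxymethyl}-3-[(1E)-hept-1-en-1-yl]-5-oxo-1-[(triethylsilyl)oxy]cyclohex-3-en-1-yl]ethyl nitrite | CCCCC/C=C/C1=C(CO[Si](c2ccccc2)(c2ccccc2)C(C)(C)C)C(=O)C[C@@](O[Si](CC)(CC)CC)(CCON=O)C1 | intermediate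
21 | (5S)-2-{[tert-butyl(diphenyl)silyl]oxymethyl}-3-[(1E)-hept-1-en-1-yl]-5-(2-hydroxyethyl)-4-nitroso-5-[(triethylsilyl)oxy]cyclohex-2-en-1-one (both C4 epimers) | CCCCC/C=C/C1=C(CO[Si](c2ccccc2)(c2ccccc2)C(C)(C)C)C(=O)C[C@@](O[Si](CC)(CC)CC)(CCO)C1N=O | intermediate
22 | (5S)-2-{[tert-butyl(diphenyl)silyl]oxymethyl}-3-[(1E)-hept-1-en-1-yl]-4-(hydroxyimino)-5-(2-hydroxyethyl)-5-[(triethylsilyl)oxy]cyclohex-2-en-1-one (oxime geometry not defined) | CCCCC/C=C/C1=C(CO[Si](c2ccccc2)(c2ccccc2)C(C)(C)C)C(=O)C[C@@](O[Si](CC)(CC)CC)(CCO)C1=NO | intermediate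
23 | 2-[(1S)-4-{[tert-butyl(diphenyl)silyl]oxymethyl}-3-[(1E)-hept-1-en-1-yl]-2,5-dioxo-1-[(triethylsilyl)oxy]cyclohex-3-en-1-yl]acetaldehyde | CCCCC/C=C/C1=C(CO[Si](c2ccccc2)(c2ccccc2)C(C)(C)C)C(=O)C[C@@](O[Si](CC)(CC)CC)(CC=O)C1=O | intermediate
24 | 2-(trimethylsilyl)ethan-1-ol | C[Si](C)(C)CCO | starting material
25 | 2-bromopropanoyl bromide | CC(Br)C(=O)Br | starting material
26 | rac-2-(trimethylsilyl)ethyl 2-bromopropanoate | CC(Br)C(=O)OCC[Si](C)(C)C | intermediate
27 | triphenyl{1-oxo-1-[2-(trimethylsilyl)ethoxy]propan-2-yl}phosphonium bromide | CC(C(=O)OCC[Si](C)(C)C)[P+](c1ccccc1)(c1ccccc1)c1ccccc1.[Br-] | intermediate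
28 | 2-(trimethylsilyl)ethyl 2-(triphenyl-λ5-phosphanylidene)propanoate | CC(=P(c1ccccc1)(c1ccccc1)c1ccccc1)C(=O)OCC[Si](C)(C)C | intermediate
29 | 2-(trimethylsilyl)ethyl (2E)-4-[(1S)-4-{[tert-butyl(diphenyl)silyl]oxymethyl}-3-[(1E)-hept-1-en-1-yl]-2,5-dioxo-1-[(triethylsilyl)oxy]cyclohex-3-en-1-yl]-2-methylbut-2-enoate | CCCCC/C=C/C1=C(CO[Si](c2ccccc2)(c2ccccc2)C(C)(C)C)C(=O)C[C@@](O[Si](CC)(CC)CC)(C/C=C(\C)C(=O)OCC[Si](C)(C)C)C1=O | intermediate
30 | 2-(trimethylsilyl)ethyl (2E)-4-[(1S)-4-{[tert-butyl(diphenyl)silyl]oxymethyl}-5-[(1E)-hept-1-en-1-yl]-6-oxo-1-[(triethylsilyl)oxy]-3-[(trimethylsilyl)oxy]cyclohexa-2,4-dien-1-yl]-2-methylbut-2-enoate | CCCCC/C=C/C1=C(CO[Si](c2ccccc2)(c2ccccc2)C(C)(C)C)C(O[Si](C)(C)C)=C[C@@](O[Si](CC)(CC)CC)(C/C=C(\C)C(=O)OCC[Si](C)(C)C)C1=O | intermediate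
31 | 2-(trimethylsilyl)ethyl (2E)-4-[(1R,6S)-6-bromo-4-{[tert-butyl(diphenyl)silyl]oxymethyl}-3-[(1E)-hept-1-en-1-yl]-2,5-dioxo-1-[(triethylsilyl)oxy]cyclohex-3-en-1-yl]-2-methylbut-2-enoate (bromine trans to the silyloxy group) | CCCCC/C=C/C1=C(CO[Si](c2ccccc2)(c2ccccc2)C(C)(C)C)C(=O)[C@@H](Br)[C@@](O[Si](CC)(CC)CC)(C/C=C(\C)C(=O)OCC[Si](C)(C)C)C1=O | intermediate
32 | 2-(trimethylsilyl)ethyl (2E)-4-[(1R,6S)-6-bromo-4-{[tert-butyl(diphenyl)silyl]oxymethyl}-3-[(1E)-hept-1-en-1-yl]-1-hydroxy-2,5-dioxocyclohex-3-en-1-yl]-2-methylbut-2-enoate | CCCCC/C=C/C1=C(CO[Si](c2ccccc2)(c2ccccc2)C(C)(C)C)C(=O)[C@@H](Br)[C@@](O)(C/C=C(\C)C(=O)OCC[Si](C)(C)C)C1=O | intermediate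
33 | 2-(trimethylsilyl)ethyl (2E)-4-[(1S,6R)-4-{[tert-butyl(diphenyl)silyl]oxymethyl}-3-[(1E)-hept-1-en-1-yl]-2,5-dioxo-7-oxabicyclo[4.1.0]hept-3-en-1-yl]-2-methylbut-2-enoate | CCCCC/C=C/C1=C(CO[Si](c2ccccc2)(c2ccccc2)C(C)(C)C)C(=O)[C@@H]2O[C@]2(C/C=C(\C)C(=O)OCC[Si](C)(C)C)C1=O | intermediate
34 | 2-(trimethylsilyl)ethyl (2E)-4-[(1S,5R,6S)-4-{[tert-butyl(diphenyl)silyl]oxymethyl}-3-[(1E)-hept-1-en-1-yl]-5-hydroxy-2-oxo-7-oxabicyclo[4.1.0]hept-3-en-1-yl]-2-methylbut-2-enoate (hydroxyl anti to the oxirane) | CCCCC/C=C/C1=C(CO[Si](c2ccccc2)(c2ccccc2)C(C)(C)C)[C@@H](O)[C@@H]2O[C@]2(C/C=C(\C)C(=O)OCC[Si](C)(C)C)C1=O | intermediate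
35 | (2E)-4-[(1S,5R,6S)-3-[(1E)-hept-1-en-1-yl]-5-hydroxy-4-(hydroxymethyl)-2-oxo-7-oxabicyclo[4.1.0]hept-3-en-1-yl]-2-methylbut-2-enoic acid | CCCCC/C=C/C1=C(CO)[C@@H](O)[C@@H]2O[C@]2(C/C=C(\C)C(=O)O)C1=O | target

## Step count and least certain steps

Total step count: 18. Longest linear sequence: 13 steps (steps 1, 2, 3, 7, 8, 9, 10, 11, 14, 15, 16, 17, 18).

**Step 7 (key step, proposed new method).** Two processes are most likely to go wrong. The first is β-elimination of the silyloxy group from the alkylnickel intermediate 15 before C–C reductive elimination, which opens the ring. The second, if the ring does form, is poor discrimination between the two enantiotopic acyl–CH2 bonds, because nothing tethers the alkyne to the ketone. The fallback uses known chemistry and moves the source of absolute configuration from the catalyst to a physical resolution. It sets out from 7 and 13, which are combined under the conditions established for the racemic ring expansion: Ni(cod)2 (zerovalent nickel) with tricyclohexylphosphine in toluene. This gives 16 together with its mirror image, the (5R)-cyclohexenone F1. The two are separated on a preparative chiral stationary phase (amylose tris(3,5-dimethylphenylcarbamate), supercritical CO2/2-propanol). The (5S) fraction is 16, where the route is rejoined. This fallback answers the enantioselectivity risk only; it does not remove the β-silyloxide elimination.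

**Step 10.** The alkoxy radical of the flexible hydroxyethyl chain may be quenched by recombination or intermolecular hydrogen abstraction before it reaches the C1–H. The dienone also absorbs part of the light, which can scramble the heptenyl double-bond geometry. The fallback postpones the pentyl group, so that an ordinary intermolecular γ-oxidation no longer meets an allylic CH2 on the alkenyl substituent. It sets out from 9 and 7 and runs as follows:
- Sonogashira coupling of 9 with vinyl bromide (PdCl2(PPh3)2, divalent palladium; CuI, monovalent copper; Et3N) gives the enyne F2.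
- The nickel ring expansion of step 7 with 7 gives the vinyl cyclohexenone F3.
- Acetal exchange with acetone catalysed by In(OTf)3 (trivalent indium) gives aldehyde F4.
- Wittig reaction with 28 gives ester F5.
- Oxidation with Rh2(cap)4 (dirhodium tetrakis(caprolactamate), divalent rhodium) and aqueous t-BuOOH turns the C1 methylene into the ketone, giving ene-dione F6.
- Cross-metathesis of the terminal vinyl group with hept-1-ene, using the second-generation Hoveyda–Grubbs catalyst (H2IMes)Cl2Ru=CH(2-i-PrO-C6H4), installs the (E)-heptenyl group and rejoins the route at 29.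

The silyloxymethyl CH2 remains a competing site in the oxidation of F5 and is shielded only by the bulky silyl group.

**Step 15.** The C4 enolate may expel triethylsilanolate (E1cB), which destroys the C6 stereocentre and leads to an achiral benzoquinone. The amide base may also transfer an electron to the ene-dione. The fallback avoids the enolate. It sets out from 29: α-tosyloxylation of the neutral enol with PhI(OH)OTs (hydroxy(tosyloxy)iodobenzene, trivalent iodine) in acetonitrile gives the tosylate F7. Acid methanolysis of the tertiary silyl ether, as in step 16, gives the hydroxy tosylate F8, which K2CO3 closes to 33, where the route is rejoined.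

**Step 17.** Hydride may enter anti to the oxirane, which is the usual sense for α,β-epoxy ketones and gives the syn epoxy alcohol; some reduction at C1 is also possible. The fallback accepts the intrinsic sense and corrects it by inversion. It sets out from 33: NaBH4 with CeCl3·7H2O (cerium trichloride heptahydrate) in MeOH at −78 °C gives the syn alcohol F9. Mitsunobu reaction with 4-nitrobenzoic acid (PPh3, diisopropyl azodicarboxylate) inverts C4 and gives the ester F10. K2CO3 in MeOH at 0 °C releases 34, where the route is rejoined.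

## Further compounds

F1 | step 7 | (5R)-2-{[tert-butyl(diphenyl)silyl]oxymethyl}-5-(2,2-dimethoxyethyl)-3-[(1E)-hept-1-en-1-yl]-5-[(triethylsilyl)oxy]cyclohex-2-en-1-one (enantiomer of 16) | CCCCC/C=C/C1=C(CO[Si](c2ccccc2)(c2ccccc2)C(C)(C)C)C(=O)C[C@](O[Si](CC)(CC)CC)(CC(OC)OC)C1
F2 | step 10 | tert-butyl(pent-4-en-2-yn-1-yloxy)diphenylsilane | C=CC#CCO[Si](c1ccccc1)(c1ccccc1)C(C)(C)C
F3 | step 10 | (5S)-2-{[tert-butyl(diphenyl)silyl]oxymethyl}-5-(2,2-dimethoxyethyl)-3-ethenyl-5-[(triethylsilyl)oxy]cyclohex-2-en-1-one | C=CC1=C(CO[Si](c2ccccc2)(c2ccccc2)C(C)(C)C)C(=O)C[C@@](O[Si](CC)(CC)CC)(CC(OC)OC)C1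
F4 | step 10 | 2-[(1S)-4-{[tert-butyl(diphenyl)silyl]oxymethyl}-3-ethenyl-5-oxo-1-[(triethylsilyl)oxy]cyclohex-3-en-1-yl]acetaldehyde | C=CC1=C(CO[Si](c2ccccc2)(c2ccccc2)C(C)(C)C)C(=O)C[C@@](O[Si](CC)(CC)CC)(CC=O)C1
F5 | step 10 | 2-(trimethylsilyl)ethyl (2E)-4-[(1R)-4-{[tert-butyl(diphenyl)silyl]oxymethyl}-3-ethenyl-5-oxo-1-[(triethylsilyl)oxy]cyclohex-3-en-1-yl]-2-methylbut-2-enoate | C=CC1=C(CO[Si](c2ccccc2)(c2ccccc2)C(C)(C)C)C(=O)C[C@@](O[Si](CC)(CC)CC)(C/C=C(\C)C(=O)OCC[Si](C)(C)C)C1
F6 | step 10 | 2-(trimethylsilyl)ethyl (2E)-4-[(1S)-4-{[tert-butyl(diphenyl)silyl]oxymethyl}-3-ethenyl-2,5-dioxo-1-[(triethylsilyl)oxy]cyclohex-3-en-1-yl]-2-methylbut-2-enoate | C=CC1=C(CO[Si](c2ccccc2)(c2ccccc2)C(C)(C)C)C(=O)C[C@@](O[Si](CC)(CC)CC)(C/C=C(\C)C(=O)OCC[Si](C)(C)C)C1=O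
F7 | step 15 | 2-(trimethylsilyl)ethyl (2E)-4-[(1S,6S)-4-{[tert-butyl(diphenyl)silyl]oxymethyl}-3-[(1E)-hept-1-en-1-yl]-6-[(4-methylbenzenesulfonyl)oxy]-2,5-dioxo-1-[(triethylsilyl)oxy]cyclohex-3-en-1-yl]-2-methylbut-2-enoate (sulfonate trans to the silyloxy group) | CCCCC/C=C/C1=C(CO[Si](c2ccccc2)(c2ccccc2)C(C)(C)C)C(=O)[C@@H](OS(=O)(=O)c2ccc(C)cc2)[C@@](O[Si](CC)(CC)CC)(C/C=C(\C)C(=O)OCC[Si](C)(C)C)C1=O
F8 | step 15 | 2-(trimethylsilyl)ethyl (2E)-4-[(1S,6S)-4-{[tert-butyl(diphenyl)silyl]oxymethyl}-3-[(1E)-hept-1-en-1-yl]-1-hydroxy-6-[(4-methylbenzenesulfonyl)oxy]-2,5-dioxocyclohex-3-en-1-yl]-2-methylbut-2-enoate | CCCCC/C=C/C1=C(CO[Si](c2ccccc2)(c2ccccc2)C(C)(C)C)C(=O)[C@@H](OS(=O)(=O)c2ccc(C)cc2)[C@@](O)(C/C=C(\C)C(=O)OCC[Si](C)(C)C)C1=O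
F9 | step 17 | 2-(trimethylsilyl)ethyl (2E)-4-[(1S,5S,6S)-4-{[tert-butyl(diphenyl)silyl]oxymethyl}-3-[(1E)-hept-1-en-1-yl]-5-hydroxy-2-oxo-7-oxabicyclo[4.1.0]hept-3-en-1-yl]-2-methylbut-2-enoate (hydroxyl syn to the oxirane) | CCCCC/C=C/C1=C(CO[Si](c2ccccc2)(c2ccccc2)C(C)(C)C)[C@H](O)[C@@H]2O[C@]2(C/C=C(\C)C(=O)OCC[Si](C)(C)C)C1=O
F10 | step 17 | (1S,2R,6S)-4-{[tert-butyl(diphenyl)silyl]oxymethyl}-5-[(1E)-hept-1-en-1-yl]-6-{(2E)-3-methyl-4-oxo-4-[2-(trimethylsilyl)ethoxy]but-2-en-1-yl}... 4-nitrobenzoate of 34 (ester oxygen on C4, anti to the oxirane) | CCCCC/C=C/C1=C(CO[Si](c2ccccc2)(c2ccccc2)C(C)(C)C)[C@@H](OC(=O)c2ccc(cc2)[N+](=O)[O-])[C@@H]2O[C@]2(C/C=C(\C)C(=O)OCC[Si](C)(C)C)C1=O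
A1 | alternative 1 | trans epoxy para-quinol triethylsilyl ether (C4–C5 oxirane anti to the C6 silyloxy group, C3 ketone, methyl ester) | CCCCC/C=C/C1=C[C@](O[Si](CC)(CC)CC)(C/C=C(\C)C(=O)OC)[C@@H]2O[C@@H]2C1=O
A2 | alternative 1 | Payne product: C5–C6 oxirane, C4 hydroxyl anti, C3 ketone, methyl ester | CCCCC/C=C/C1=C[C@@]2(C/C=C(\C)C(=O)OC)O[C@H]2[C@H](O)C1=O
A3 | alternative 2 | acyclic epoxy enyne with C1 ethynyl carbinol silyl ether and C3 methylidene | C#C[C@@H](O[Si](CC)(CC)CC)[C@@]1(C/C=C(\C)C(=O)OC)O[C@H]1[C@H](O[Si](C)(C)C(C)(C)C)C(=C)CO[Si](C)(C)C(C)(C)C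
A4 | alternative 2 | 2-vinylcyclohexene epoxide with silylated C1 and C4 carbinols | C=CC1=C(CO[Si](C)(C)C(C)(C)C)[C@@H](O[Si](C)(C)C(C)(C)C)[C@@H]2O[C@]2(C/C=C(\C)C(=O)OC)[C@@H]1O[Si](CC)(CC)CC
A5 | alternative 3 | acyclic epoxy aldehyde with C3 alkenyl iodide (iodine cis to C1) | O=C[C@@H]1O[C@]1(C/C=C(\C)C(=O)OC)[C@H](O[Si](CC)(CC)CC)/C(/C=C/CCCCC)=C(\I)CO[Si](C)(C)C(C)(C)C
A6 | alternative 3 | epoxy cyclohexenol with free C4 hydroxyl and silylated C1 carbinol | CCCCC/C=C/C1=C(CO[Si](C)(C)C(C)(C)C)[C@@H](O)[C@@H]2O[C@]2(C/C=C(\C)C(=O)OC)[C@@H]1O[Si](CC)(CC)CC
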